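The cyclopentenone ring (C1'–C5': C1' ketone, C2' amide-bearing, C3' enol, C4'/C5' methylenes) is the enol of a symmetric 2-acylaminocyclopentane-1,3-dione, that is, a cyclised N-acyl 5-aminolevulinic acid. The ring is therefore carried as an open-chain N-acyl 5-aminolevulinate pentafluorophenyl ester while the epoxycyclohexenone core and the all-E triene are assembled (asymmetric quinone-monoketal epoxidation, alkenyllithium addition anti to the epoxide, Stille union). It is closed last: a biomimetic, magnesium-mediated soft-enolisation Dieckmann condensation joins the nitrogen-bearing methylene carbon (future C2') to the ester carbonyl (future C1'), creating the carbocycle and its vinylogous-acid enol in one operation. Ketal hydrolysis then gives the target.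

Key step: step 12

The sense of induction in step 5 is not assigned in advance; whichever pseudoenantiomer of the catalyst is found to deliver the (1R,6S)-epoxide is used.

Step 1
Reactants: 1 cyclohexanecarboxaldehyde; 2 triethyl (E)-4-phosphonocrotonate
Product: 3 ethyl (2E,4E)-5-cyclohexylpenta-2,4-dienoate
Conditions: LiN(SiMe3)2, THF, −78 °C → rt
Reagents that add atoms: none
Why: Vinylogous Horner–Wadsworth–Emmons olefination: the lithiated phosphonocrotonate adds to the unhindered aldehyde through its phosphorus-bearing carbon and the stabilised adduct collapses to the thermodynamically favoured (E)-alkene, the existing (E)-enoate geometry being retained.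

Step 2
Reactants: 3 ethyl (2E,4E)-5-cyclohexylpenta-2,4-dienoate
Product: 4 (2E,4E)-5-cyclohexylpenta-2,4-dienoic acid
Conditions: LiOH, THF/MeOH/H2O, rt; then 1 M HCl
Reagents that add atoms: lithium hydroxide, [Li+].[OH-]
Why: Saponification of an unhindered ethyl ester by hydroxide through acyl–oxygen cleavage, which leaves the (2E,4E)-diene untouched.

Step 3
Reactants: 4 (2E,4E)-5-cyclohexylpenta-2,4-dienoic acid; 5 2,5-dimethoxyaniline
Product: 7 (2E,4E)-5-cyclohexyl-N-(2,5-dimethoxyphenyl)penta-2,4-dienamide, via (2E,4E)-5-cyclohexylpenta-2,4-dienoyl chloride 6 (not isolated)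
Conditions: (COCl)2, cat. DMF, CH2Cl2, 0 °C → rt; then 5, pyridine, CH2Cl2, 0 °C → rt
Reagents that add atoms: oxalyl chloride, O=C(Cl)C(=O)Cl (chlorine of intermediate 6 only)
Why: Acid chloride formation with oxalyl chloride under DMF catalysis followed by N-acylation of the aniline (amide formation of the Schotten–Baumann type with pyridine as acid scavenger), neither of which affects the diene.

Step 4
Reactants: 7 (2E,4E)-5-cyclohexyl-N-(2,5-dimethoxyphenyl)penta-2,4-dienamide
Product: 8 (2E,4E)-5-cyclohexyl-N-(6,6-dimethoxy-3-oxocyclohexa-1,4-dien-1-yl)penta-2,4-dienamide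
Conditions: PhI(OAc)2, MeOH, 0 °C → rt; aq. NaHCO3 work-up
Reagents that add atoms: methanol, CO; water, O
Why: Oxidative dearomatisation of the para-dimethoxyarene by the trivalent iodine reagent in methanol: methanol is captured at the methoxy carbon ortho to nitrogen, whereas the remote methoxy-oxocarbenium centre, made labile by vinylogous donation from the amide nitrogen, loses its methyl group as methanol on attack of water, so that the quinone monoketal with the ketone para to the ketal is formed regioselectively.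

Step 5
Reactants: 8 (2E,4E)-5-cyclohexyl-N-(6,6-dimethoxy-3-oxocyclohexa-1,4-dien-1-yl)penta-2,4-dienamide
Product: 9 (2E,4E)-5-cyclohexyl-N-[(1R,6S)-2,2-dimethoxy-5-oxo-7-oxabicyclo[4.1.0]hept-3-en-3-yl]penta-2,4-dienamide
Conditions: t-BuOOH, NaOH (aq.), N-benzylcinchoninium or N-benzylcinchonidinium chloride (cat.; the one that gives the (1R,6S)-epoxide), toluene, rt; recrystallisation
Reagents that add atoms: tert-butyl hydroperoxide, CC(C)(C)OO
Why: Weitz–Scheffer nucleophilic epoxidation under chiral phase-transfer catalysis: the tert-butyl hydroperoxide anion, ion-paired with the cinchona-derived cation, adds to the only unsubstituted enone double bond (the amide-bearing one is deactivated as a vinylogous amide) and the chiral ion pair differentiates its enantiotopic faces, setting both epoxide stereocentres (cis by ring constraint) in the (1R,6S) sense, with recrystallisation to raise the enantiomeric purity.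

Step 6
Reactants: 9 (2E,4E)-5-cyclohexyl-N-[(1R,6S)-2,2-dimethoxy-5-oxo-7-oxabicyclo[4.1.0]hept-3-en-3-yl]penta-2,4-dienamide; 10 (E)-1,2-bis(tributylstannyl)ethene
Product: 12 (2E,4E)-5-cyclohexyl-N-[(1R,5S,6S)-5-hydroxy-2,2-dimethoxy-5-[(E)-2-(tributylstannyl)ethenyl]-7-oxabicyclo[4.1.0]hept-3-en-3-yl]penta-2,4-dienamide, via (E)-2-(tributylstannyl)ethenyllithium 11 (not isolated)
Conditions: 10 (3.3 equiv), n-BuLi (3.0 equiv), THF, −78 °C; then 9, −78 °C; aq. NH4Cl
Reagents that add atoms: none
Why: Tin–lithium exchange gives the (E)-alkenyllithium with retention, and after the first equivalent has deprotonated the amide N–H a further equivalent adds 1,2 to the ketone from the face opposite to the epoxide oxygen (steric and electrostatic shielding by the epoxide), so that the new tertiary carbinol carries its hydroxyl syn to the epoxide (5S in this stannane).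

Step 7
Reactants: 13 glutaconaldehyde potassium salt (potassium (1E,3E)-5-oxopenta-1,3-dien-1-olate)
Product: 14 (2E,4E)-5-bromopenta-2,4-dienal
Conditions: PPh3, Br2, CH2Cl2, 0 °C → rt
Reagents that add atoms: bromine, BrBr (delivered as Ph3PBr2)
Why: Deoxybromination of the enolate (Appel-type): Ph3PBr2 converts the enolate oxygen into an oxyphosphonium leaving group that bromide displaces by addition–elimination, and the fully conjugated bromodienal settles in the (2E,4E) geometry.

Step 8
Reactants: 14 (2E,4E)-5-bromopenta-2,4-dienal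
Product: 15 (2E,4E)-5-bromopenta-2,4-dienoic acid
Conditions: NaClO2, NaH2PO4, 2-methyl-2-butene, t-BuOH/H2O, 0 °C → rt
Reagents that add atoms: sodium chlorite, [Na+].[O-]Cl=O
Why: Pinnick oxidation: chlorous acid oxidises the aldehyde selectively to the acid while 2-methyl-2-butene scavenges the hypochlorous acid that would otherwise attack the bromodiene.

Step 9
Reactants: 15 (2E,4E)-5-bromopenta-2,4-dienoic acid; 16 5-aminolevulinic acid hydrochloride (5-amino-4-oxopentanoic acid hydrochloride)
Product: 18 5-[(2E,4E)-5-bromopenta-2,4-dienamido]-4-oxopentanoic acid, via (2E,4E)-5-bromopenta-2,4-dienoyl chloride 17 (not isolated)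
Conditions: (COCl)2, cat. DMF, CH2Cl2, 0 °C; then 16, NaHCO3, THF/H2O, 0 °C; then 1 M HCl to pH 2–3
Reagents that add atoms: oxalyl chloride, O=C(Cl)C(=O)Cl (chlorine of intermediate 17 only)
Why: Schotten–Baumann N-acylation: the acid chloride captures the amine of 5-aminolevulinic acid as soon as bicarbonate sets it free, faster than the self-condensation of the free α-amino ketone, and acidification returns the carboxylic acid.

Step 10
Reactants: 18 5-[(2E,4E)-5-bromopenta-2,4-dienamido]-4-oxopentanoic acid
Product: 19 pentafluorophenyl 5-[(2E,4E)-5-bromopenta-2,4-dienamido]-4-oxopentanoate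
Conditions: C6F5OH, DCC, EtOAc, 0 °C → rt
Reagents that add atoms: pentafluorophenol, Oc1c(F)c(F)c(F)c(F)c1F
Why: Carbodiimide esterification (Steglich-type active ester formation): the acidic pentafluorophenol traps the O-acylisourea rapidly, giving a bench-stable active ester without involving the ketone or the secondary amide.

Step 11
Reactants: 12 (2E,4E)-5-cyclohexyl-N-[(1R,5S,6S)-5-hydroxy-2,2-dimethoxy-5-[(E)-2-(tributylstannyl)ethenyl]-7-oxabicyclo[4.1.0]hept-3-en-3-yl]penta-2,4-dienamide; 19 pentafluorophenyl 5-[(2E,4E)-5-bromopenta-2,4-dienamido]-4-oxopentanoate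
Product: 20 (2E,4E)-5-cyclohexyl-N-[(1R,5R,6S)-5-[(1E,3E,5E)-7-{[2,5-dioxo-5-(pentafluorophenoxy)pentyl]amino}-7-oxohepta-1,3,5-trien-1-yl]-5-hydroxy-2,2-dimethoxy-7-oxabicyclo[4.1.0]hept-3-en-3-yl]penta-2,4-dienamide
Conditions: PdCl2(MeCN)2 (cat.), DMF (amine-free), rt, dark
Reagents that add atoms: none
Why: Stille coupling: zerovalent palladium generated from PdCl2(MeCN)2 inserts into the alkenyl C–Br bond, transmetalation with the alkenylstannane and reductive elimination join the two sp2 carbons with retention of both alkene geometries, and the neutral, ligand-free conditions spare the active ester, the epoxide, the ketal and the free hydroxyl.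

Step 12
Reactants: 20 (2E,4E)-5-cyclohexyl-N-[(1R,5R,6S)-5-[(1E,3E,5E)-7-{[2,5-dioxo-5-(pentafluorophenoxy)pentyl]amino}-7-oxohepta-1,3,5-trien-1-yl]-5-hydroxy-2,2-dimethoxy-7-oxabicyclo[4.1.0]hept-3-en-3-yl]penta-2,4-dienamide
Product: 21 (2E,4E)-5-cyclohexyl-N-[(1R,5R,6S)-5-hydroxy-5-[(1E,3E,5E)-7-[(2-hydroxy-5-oxocyclopent-1-en-1-yl)amino]-7-oxohepta-1,3,5-trien-1-yl]-2,2-dimethoxy-7-oxabicyclo[4.1.0]hept-3-en-3-yl]penta-2,4-dienamide
Conditions: MgBr2·OEt2 (3 equiv), i-Pr2NEt (4 equiv), CH2Cl2 (0.005 M), 0 °C → rt; pH 4 buffer, 0 °C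
Reagents that add atoms: none
Why: MgBr2·OEt2 and i-Pr2NEt enolise the ketone of the 5-aminolevulinate chain reversibly, the magnesium enolate on the nitrogen-bearing methylene carbon attacks the pentafluorophenyl ester carbonyl with loss of pentafluorophenoxide, and the resulting 2-acylaminocyclopentane-1,3-dione is at once deprotonated to its magnesium enolate, which gives the 2-amido-3-hydroxycyclopent-2-enone on mildly acidic work-up. The closest known reaction types are the Dieckmann condensation of 4-oxoalkanoates to cyclopentane-1,3-diones and the magnesium-bromide-mediated soft-enolisation acylation of ketones by pentafluorophenyl esters, combined here in an intramolecular, biomimetic sense. The ring closes in a 5-exo-trig (enolexo) mode, forming the bond between the amide-bearing carbon C2' and the carbonyl carbon C1', and no stereocentre is created. The step needs acylation at carbon instead of oxygen or nitrogen and reaction of the nitrogen-side enolate instead of the chain-side one: only the nitrogen-side enolate can reach the ester through a five-membered transition state (the other would close a three-membered ring), and any enol lactone or six-membered imide remains an acyl donor that pentafluorophenoxide can reopen, whereas the C-acylated product is withdrawn irreversibly as the enolate of a vinylogous acid. The epoxide must stay closed, which the substrate secures because with the ketone still masked as the dimethyl ketal both epoxide carbons are neopentyl-like and shielded from bromide, and the tertiary alkoxide, being syn to the epoxide oxygen, cannot undergo a Payne shift. High dilution suppresses intermolecular Claisen condensation.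

Step 13
Reactants: 21 (2E,4E)-5-cyclohexyl-N-[(1R,5R,6S)-5-hydroxy-5-[(1E,3E,5E)-7-[(2-hydroxy-5-oxocyclopent-1-en-1-yl)amino]-7-oxohepta-1,3,5-trien-1-yl]-2,2-dimethoxy-7-oxabicyclo[4.1.0]hept-3-en-3-yl]penta-2,4-dienamide
Product: 22 (2E,4E)-5-cyclohexyl-N-[(1R,5R,6S)-5-hydroxy-5-[(1E,3E,5E)-7-[(2-hydroxy-5-oxocyclopent-1-en-1-yl)amino]-7-oxohepta-1,3,5-trien-1-yl]-2-oxo-7-oxabicyclo[4.1.0]hept-3-en-3-yl]penta-2,4-dienamide
Conditions: montmorillonite K10 clay, CH2Cl2, rt
Reagents that add atoms: water, O
Why: Acid-clay-promoted ketal hydrolysis through the methoxy-oxocarbenium ion under heterogeneous, weakly nucleophilic conditions that should spare the epoxide, the tertiary alcohol, the polyenes and the vinylogous acid and that touch no stereocentre.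

Compound list
1 | cyclohexanecarboxaldehyde | O=CC1CCCCC1 | starting material
2 | triethyl (E)-4-phosphonocrotonate | CCOC(=O)/C=C/CP(=O)(OCC)OCC | starting material
3 | ethyl (2E,4E)-5-cyclohexylpenta-2,4-dienoate | CCOC(=O)/C=C/C=C/C1CCCCC1 | intermediate
4 | (2E,4E)-5-cyclohexylpenta-2,4-dienoic acid | OC(=O)/C=C/C=C/C1CCCCC1 | intermediate
5 | 2,5-dimethoxyaniline | COc1ccc(OC)c(N)c1 | starting material
6 | (2E,4E)-5-cyclohexylpenta-2,4-dienoyl chloride | ClC(=O)/C=C/C=C/C1CCCCC1 | intermediate (not isolated)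
7 | (2E,4E)-5-cyclohexyl-N-(2,5-dimethoxyphenyl)penta-2,4-dienamide | COc1ccc(OC)c(NC(=O)/C=C/C=C/C2CCCCC2)c1 | intermediate
8 | (2E,4E)-5-cyclohexyl-N-(6,6-dimethoxy-3-oxocyclohexa-1,4-dien-1-yl)penta-2,4-dienamide | O=C(/C=C/C=C/C1CCCCC1)NC1=CC(=O)C=CC1(OC)OC | intermediate
9 | (2E,4E)-5-cyclohexyl-N-[(1R,6S)-2,2-dimethoxy-5-oxo-7-oxabicyclo[4.1.0]hept-3-en-3-yl]penta-2,4-dienamide | O=C(/C=C/C=C/C1CCCCC1)NC1=CC(=O)[C@H]2O[C@H]2C1(OC)OC | intermediate
10 | (E)-1,2-bis(tributylstannyl)ethene | CCCC[Sn](CCCC)(CCCC)/C=C/[Sn](CCCC)(CCCC)CCCC | starting material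
11 | (E)-2-(tributylstannyl)ethenyllithium | [Li]/C=C/[Sn](CCCC)(CCCC)CCCC | intermediate (not isolated)
12 | (2E,4E)-5-cyclohexyl-N-[(1R,5S,6S)-5-hydroxy-2,2-dimethoxy-5-[(E)-2-(tributylstannyl)ethenyl]-7-oxabicyclo[4.1.0]hept-3-en-3-yl]penta-2,4-dienamide | O=C(/C=C/C=C/C1CCCCC1)NC1=C[C@](O)(/C=C/[Sn](CCCC)(CCCC)CCCC)[C@H]2O[C@H]2C1(OC)OC | intermediate
13 | glutaconaldehyde potassium salt (potassium (1E,3E)-5-oxopenta-1,3-dien-1-olate) | [K+].[O-]/C=C/C=C/C=O | starting material
14 | (2E,4E)-5-bromopenta-2,4-dienal | O=C/C=C/C=C/Br | intermediate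
15 | (2E,4E)-5-bromopenta-2,4-dienoic acid | OC(=O)/C=C/C=C/Br | intermediate
16 | 5-aminolevulinic acid hydrochloride | Cl.NCC(=O)CCC(=O)O | starting material
17 | (2E,4E)-5-bromopenta-2,4-dienoyl chloride | ClC(=O)/C=C/C=C/Br | intermediate (not isolated)
18 | 5-[(2E,4E)-5-bromopenta-2,4-dienamido]-4-oxopentanoic acid | OC(=O)CCC(=O)CNC(=O)/C=C/C=C/Br | intermediate
19 | pentafluorophenyl 5-[(2E,4E)-5-bromopenta-2,4-dienamido]-4-oxopentanoate | O=C(CCC(=O)CNC(=O)/C=C/C=C/Br)Oc1c(F)c(F)c(F)c(F)c1F | intermediate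
20 | (2E,4E)-5-cyclohexyl-N-[(1R,5R,6S)-5-[(1E,3E,5E)-7-{[2,5-dioxo-5-(pentafluorophenoxy)pentyl]amino}-7-oxohepta-1,3,5-trien-1-yl]-5-hydroxy-2,2-dimethoxy-7-oxabicyclo[4.1.0]hept-3-en-3-yl]penta-2,4-dienamide | O=C(/C=C/C=C/C1CCCCC1)NC1=C[C@](O)(/C=C/C=C/C=C/C(=O)NCC(=O)CCC(=O)Oc2c(F)c(F)c(F)c(F)c2F)[C@H]2O[C@H]2C1(OC)OC | intermediate
21 | (2E,4E)-5-cyclohexyl-N-[(1R,5R,6S)-5-hydroxy-5-[(1E,3E,5E)-7-[(2-hydroxy-5-oxocyclopent-1-en-1-yl)amino]-7-oxohepta-1,3,5-trien-1-yl]-2,2-dimethoxy-7-oxabicyclo[4.1.0]hept-3-en-3-yl]penta-2,4-dienamide | O=C(/C=C/C=C/C1CCCCC1)NC1=C[C@](O)(/C=C/C=C/C=C/C(=O)NC2=C(O)CCC2=O)[C@H]2O[C@H]2C1(OC)OC | intermediate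
22 | (2E,4E)-5-cyclohexyl-N-[(1R,5R,6S)-5-hydroxy-5-[(1E,3E,5E)-7-[(2-hydroxy-5-oxocyclopent-1-en-1-yl)amino]-7-oxohepta-1,3,5-trien-1-yl]-2-oxo-7-oxabicyclo[4.1.0]hept-3-en-3-yl]penta-2,4-dienamide | O=C(/C=C/C=C/C1CCCCC1)NC1=C[C@](O)(/C=C/C=C/C=C/C(=O)NC2=C(O)CCC2=O)[C@H]2O[C@H]2C1=O | target

Total step count: 13. Longest linear sequence: 9 steps (steps 1, 2, 3, 4, 5, 6, 11, 12, 13); steps 7–10 form the convergent branch.

Steps most likely to fail

Step 12 (ring closure on the complete skeleton). The acylation may be diverted to oxygen or nitrogen (enol lactone or six-membered imide) without funnelling on to the dione, or the magnesium Lewis acid may open the epoxide or ionise the ketal before the carbon–carbon bond forms. Fallback: the closure is moved to the small fragment, and the union is then made with the ring already in place. The fallback sets out from 19, taken up only after 12 is in hand, so that the cyclopentenone is still the last ring to close. The same Dieckmann closure is applied to 19 (MgBr2·OEt2, i-Pr2NEt, CH2Cl2); excess reagent, longer times and warming are tolerable there because no epoxide, ketal or carbinol is present. It should give (2E,4E)-5-bromo-N-(2-hydroxy-5-oxocyclopent-1-en-1-yl)penta-2,4-dienamide F1. Stille coupling of F1 with stannane 12 (PdCl2(MeCN)2, DMF, rt) then gives 21, where the route is rejoined before step 13.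

Step 13 (ketal hydrolysis on the finished skeleton). Acid may ionise the tertiary, triene-conjugated carbinol or open the epoxide, and the polar vinylogous acid may be retained irreversibly on the clay. Fallback: the ketone is unmasked before the fragments are joined, so that the ring closure becomes the very last operation. Setting out from 12, montmorillonite K10 in CH2Cl2 should give (2E,4E)-5-cyclohexyl-N-[(1R,5S,6S)-5-hydroxy-2-oxo-5-[(E)-2-(tributylstannyl)ethenyl]-7-oxabicyclo[4.1.0]hept-3-en-3-yl]penta-2,4-dienamide F2. Stille coupling of F2 with 19 should give (2E,4E)-5-cyclohexyl-N-[(1R,5R,6S)-5-[(1E,3E,5E)-7-{[2,5-dioxo-5-(pentafluorophenoxy)pentyl]amino}-7-oxohepta-1,3,5-trien-1-yl]-5-hydroxy-2-oxo-7-oxabicyclo[4.1.0]hept-3-en-3-yl]penta-2,4-dienamide F3. The magnesium-mediated Dieckmann closure of F3, run at 0 °C with the minimum of MgBr2·OEt2 to protect the epoxy ketone, then delivers target 22 directly.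

Step 5 (asymmetric epoxidation). Facial discrimination by the chiral ion pair may be poor with the N-dienoyl substituent, and turnover of the deprotonated vinylogous amide may be slow. Fallback: the epoxidation is run on the crystalline tert-butyl carbamate and the dienoyl group is introduced afterwards. Setting out from 5, Boc2O should give tert-butyl N-(2,5-dimethoxyphenyl)carbamate F4. PhI(OAc)2 in MeOH should give tert-butyl N-(6,6-dimethoxy-3-oxocyclohexa-1,4-dien-1-yl)carbamate F5. The same phase-transfer epoxidation, followed by recrystallisation, should give tert-butyl N-[(1R,6S)-2,2-dimethoxy-5-oxo-7-oxabicyclo[4.1.0]hept-3-en-3-yl]carbamate F6. TFA in CH2Cl2 at 0 °C removes the carbamate to give (1S,6R)-4-amino-5,5-dimethoxy-7-oxabicyclo[4.1.0]hept-3-en-2-one F7. N-acylation of F7 with acid chloride 6 (LiOt-Bu, THF, −78 °C → 0 °C) returns to 9.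

Further compounds
F1 | step 12 | (2E,4E)-5-bromo-N-(2-hydroxy-5-oxocyclopent-1-en-1-yl)penta-2,4-dienamide | O=C(/C=C/C=C/Br)NC1=C(O)CCC1=O
F2 | step 13 | (2E,4E)-5-cyclohexyl-N-[(1R,5S,6S)-5-hydroxy-2-oxo-5-[(E)-2-(tributylstannyl)ethenyl]-7-oxabicyclo[4.1.0]hept-3-en-3-yl]penta-2,4-dienamide | O=C(/C=C/C=C/C1CCCCC1)NC1=C[C@](O)(/C=C/[Sn](CCCC)(CCCC)CCCC)[C@H]2O[C@H]2C1=O
F3 | step 13 | (2E,4E)-5-cyclohexyl-N-[(1R,5R,6S)-5-[(1E,3E,5E)-7-{[2,5-dioxo-5-(pentafluorophenoxy)pentyl]amino}-7-oxohepta-1,3,5-trien-1-yl]-5-hydroxy-2-oxo-7-oxabicyclo[4.1.0]hept-3-en-3-yl]penta-2,4-dienamide | O=C(/C=C/C=C/C1CCCCC1)NC1=C[C@](O)(/C=C/C=C/C=C/C(=O)NCC(=O)CCC(=O)Oc2c(F)c(F)c(F)c(F)c2F)[C@H]2O[C@H]2C1=O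
F4 | step 5 | tert-butyl N-(2,5-dimethoxyphenyl)carbamate | COc1ccc(OC)c(NC(=O)OC(C)(C)C)c1
F5 | step 5 | tert-butyl N-(6,6-dimethoxy-3-oxocyclohexa-1,4-dien-1-yl)carbamate | CC(C)(C)OC(=O)NC1=CC(=O)C=CC1(OC)OC
F6 | step 5 | tert-butyl N-[(1R,6S)-2,2-dimethoxy-5-oxo-7-oxabicyclo[4.1.0]hept-3-en-3-yl]carbamate | CC(C)(C)OC(=O)NC1=CC(=O)[C@H]2O[C@H]2C1(OC)OC
F7 | step 5 | (1S,6R)-4-amino-5,5-dimethoxy-7-oxabicyclo[4.1.0]hept-3-en-2-one | NC1=CC(=O)[C@H]2O[C@H]2C1(OC)OC
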